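(The numbers in the tables were computed from invented constants; noise was put on by code.)

**No slope.** A straight-line rate cannot be read from the summer run: its last reading, 0.5%, lies below its first, 0.6%, with a scatter of 0.3 percentage points. Nor does a line suit the spring run, where from 12.0 h to 30.0 h time grows 2.50-fold and target 4.75-fold, near the square, 6.25. So we read target as (t/τ) squared, with τ the clock time at which that curve would reach the whole charge: a lag, as from a stock in between.

| setting | summer | spring | Wednesday's | Sunday's |
|---|---|---|---|---|
| starting material | 10 mM | 10 mM | 10 mM | 10 mM |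
| capture agent | 6.2 mM | 6.8 mM | 10.0 mM | 5.00 mM |
| temperature | 10 °C | 25 °C | 35 °C | 15 °C |
| remark | run made earlier | run made earlier |  |  |
| time |  |  | 30 h | 30 h |

- summer (time / h: target / %): 8.00: 0.6; 30.0: 0.1; 48.0: 0.2; 72.0: 0.5
- spring (time / h: target / %): 4.00: 0; 12.0: 0.8; 25.0: 2.2; 30.0: 3.8

(each reading ± 0.3 percentage points)

1. which one finishes higher in amount of target, in percent of the starting material charged ("neither" within 2 percentage points) (Wednesday's / Sunday's / neither)
2. amount of target at the end, in percent of the starting material charged, Wednesday's
3. amount of target at the end, in percent of the starting material charged, Sunday's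

- a reading or a percentage of target counts all its forms, free or not

**Common clock.** Least squares of target against t squared, through the origin, give τ as 158 h for the spring run and 1020 h for the summer run. If warming multiplies every step by one Arrhenius factor f, τ shrinks as 1/f, and the two clock times give 87.3 kJ mol⁻¹, a loose reading: the clock energy E, the apparent activation energy of the whole lag. Both runs held nearly the same capture agent, 6.2 mM and 6.8 mM, so we leave it out of the reckoning.

**First round.** The dose D is (f t/τ) squared, with τ from the spring run and f counted from it. Wednesday's has f = 3.13 and D = 35.5%. Sunday's has f = 0.295 and D = 0.314%.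

**Weak link.** Wednesday's dose assumes the feed stays whole. Suppose instead that the rate follows the feed left, which over the run falls short by about half of the final target y, so y = D(1 − y/2). Putting D in gives 29.2%, and putting that back gives 30.4%. Sunday's dose, far smaller, stands uncorrected. We commit to Wednesday's as the higher flask.

**The forecast** names Wednesday's, with 24% and 0.6%, from a rate that “implies a high activation energy”.

**Result.** Wednesday's gives 30.2% and Sunday's 0.231%, so Wednesday's finishes higher.

    starting material → intermediate A (k = 1.80 h⁻¹, Ea = 99.0 kJ mol⁻¹)
    intermediate A ⇌ intermediate B (K = 6.20, k = 0.0380 h⁻¹, Ea = 101 kJ mol⁻¹, ΔH = −64.0 kJ mol⁻¹)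
    intermediate B → target (k = 0.0900 h⁻¹, Ea = 105 kJ mol⁻¹)
    intermediate B ⇌ intermediate C (K = 2.40, k = 0.770 h⁻¹, Ea = 105 kJ mol⁻¹, ΔH = 19.0 kJ mol⁻¹)
    intermediate B → intermediate D (k = 0.200 h⁻¹, Ea = 105 kJ mol⁻¹)
    intermediate D → intermediate E (k = 0.190 h⁻¹, Ea = 108 kJ mol⁻¹)
    intermediate E → target (k = 0.150 h⁻¹, Ea = 105 kJ mol⁻¹)
    crystals ⇌ target, rate k8*(cs8 - [target]) while solid is left; crystals form when [target] > cs8 (solubility = 5.30 mM, k = 0.850 h⁻¹)
    capture agent + intermediate C → trapped intermediate (k = 4.30 L mol⁻¹ h⁻¹, Ea = 76.0 kJ mol⁻¹)
    starting material + intermediate E → side product (k = 2.80 L mol⁻¹ h⁻¹, Ea = 58.0 kJ mol⁻¹)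
    (constants at 35 °C)

In Wednesday's, starting material has a half-life of 0.39 h by its own step, much shorter than the 11.4 h by which half of the turnover of intermediate A into intermediate B is done. Intermediate A, the resting state, still holds 33.2% of Wednesday's charge at 30.0 h. With the clock energy 87.3 kJ mol⁻¹, the same flask as Wednesday's at 20 °C gets a dose of 1.09%, and that flask stands at 0.948%.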